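**Plan**

- Retrosynthesis: (a) the bond between C4 of the dienone ring (ring B) and the ethylene linker is cut as a Stork–Danheiser union; (b) ring A is cut at C4a–C5 and C8–C8a, a [4+2] disconnection to 2-methoxy-3,5-dimethylbenzoquinone and a 3-silyloxy-4-methylpenta-1,3-diene; (c) in the right half the oxepane C–O bond and the cyclohexane C5a–C6 bond are cut together, an epoxide-opening cascade of a geranylacetone-derived diepoxy enol silane.
- Enabling feature: ring B of the target (C1 enol, C2 ketone, C3=C4 enone, quaternary C4a) is a quinone-level ring, the diosphenol tautomer of an ene-1,2-dione. Ring A carries its C7 ketone next to the C8 gem-dimethyl carbon, which is the imprint of a 2-silyloxydiene with a CMe2 terminus.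
- Forward order: ring B is bought as a quinone and ring A is annulated onto it (step 5). The oxepane and then the cyclohexane of the right half arise in one cascade (step 11). The halves are joined last (step 17), with all three masked carbonyl groups unveiled in the same flask.
- Stereochemistry: C4a comes from the catalyst-controlled cycloaddition (C8a is sacrificial). C9a and C5a come from Shi epoxidation and anti opening of the epoxide. C6 is set by equilibration α to a ketone, and C7 by hydrogenation anti to the axial angular methyl group.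

Key step: step 5

Remark: in step 5 the acid is used as the antipode that leads to the (4aR,8aS) adduct; one calibration run settles the choice.

**Route**

Step 1
Reactants: 1 2,6-dimethyl-1,4-benzoquinone
Product: 3 3-bromo-2,6-dimethyl-1,4-benzoquinone, via dibromide 2 (not isolated)
Conditions: Br2 (1.0 equiv), AcOH, rt; then NaOAc, 60 °C
Reagents that add atoms: bromine, BrBr
Why: Addition of bromine across one of the two equivalent ring double bonds followed by acetate-mediated dehydrobromination (quinone halogenation by addition–elimination) should give the monobromoquinone, in which no stereocenter remains.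

Step 2
Reactants: 3 3-bromo-2,6-dimethyl-1,4-benzoquinone
Product: 4 2-methoxy-3,5-dimethyl-1,4-benzoquinone
Conditions: NaOMe (1.05 equiv), MeOH, 0 °C
Reagents that add atoms: sodium methoxide, [Na+].[O-]C
Why: Addition–elimination of methoxide at the bromine-bearing carbon of a haloquinone (vinylogous acyl substitution) installs the methoxy group that later directs the cycloaddition and serves as the Stork–Danheiser leaving group.

Step 3
Reactants: 5 4-methylpent-1-en-3-ol
Product: 6 4-methylpent-1-en-3-one
Conditions: Dess–Martin periodinane, CH2Cl2, 0 °C to rt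
Reagents that add atoms: none
Why: Dess–Martin oxidation of a secondary allylic alcohol should give the vinyl ketone under neutral conditions that avoid Michael addition and polymerisation.

Step 4
Reactants: 6 4-methylpent-1-en-3-one
Product: 7 4-methyl-3-[(triisopropylsilyl)oxy]penta-1,3-diene
Conditions: i-Pr3SiOTf, Et3N, Et2O, 0 °C
Reagents that add atoms: triisopropylsilyl triflate, CC(C)[Si](OS(=O)(=O)C(F)(F)F)(C(C)C)C(C)C
Why: Soft enolisation of the vinyl ketone (O-silylation, then loss of the only α'-hydrogen, the isopropyl methine) gives the 2-silyloxydiene regiospecifically, as in the standard preparation of 2-silyloxybutadienes.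

Step 5
Reactants: 4 2-methoxy-3,5-dimethyl-1,4-benzoquinone; 7 4-methyl-3-[(triisopropylsilyl)oxy]penta-1,3-diene
Product: 8 (4aR,8aS)-2-methoxy-3,4a,8,8-tetramethyl-7-[(triisopropylsilyl)oxy]-4a,5,8,8a-tetrahydronaphthalene-1,4-dione (cis-fused)
Conditions: 3,3'-bis(2,4,6-triisopropylphenyl)-1,1'-binaphthyl-2,2'-diyl N-triflylphosphoramide (5 mol %, antipode chosen for the (4aR,8aS) adduct), toluene, −78 to −40 °C
Reagents that add atoms: none
Why: Proposed new method: the chiral acid binds the most basic oxygen of 4, the C4 vinylogous-ester carbonyl conjugated with the C2 methoxy group, so that C6 (the only unsubstituted ring carbon) becomes the electrophilic terminus and is attacked by the enol-ether-activated CMe2 terminus of 7, after which the CH2 terminus closes onto C5 in a highly asynchronous normal-demand Diels–Alder reaction (limiting form: Mukaiyama–Michael addition followed by Michael ring closure inside the chiral ion pair). The closest known reaction types are the BF3-promoted, regio-reversed Diels–Alder reactions of 2-methoxy-5-methylbenzoquinone, the AlBr3/AlMe3-promoted cycloadditions of hindered 2-silyloxydienes, and the N-triflylphosphoramide-catalysed enantioselective Diels–Alder reaction of enones with silyloxydienes; their combination on a quinone is what is new. Ring A is closed as a six-membered carbocycle by intermolecular [4+2] cycloaddition across the C5=C6 bond of the quinone (6-endo-trig closure of the second bond in the stepwise limit), suprafacial on both partners, so the ring fusion is cis. The quaternary C4a center and the sacrificial C8a center are therefore set together: the chiral phosphoramide anion shields one face of the bound quinone (absolute control), and their cis relationship follows from the suprafacial addition. The step needs site selectivity (the methoxy-bearing, tetrasubstituted C2=C3 bond is electron-rich and should stay inert), regioselectivity (secured by acid binding at C4=O and reinforced sterically, since the hindered CMe2 terminus meets the C–H carbon and the CH2 terminus meets the C–Me carbon) and enantioselectivity (catalyst).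

Step 6
Reactants: 8 (4aR,8aS)-2-methoxy-3,4a,8,8-tetramethyl-7-[(triisopropylsilyl)oxy]-4a,5,8,8a-tetrahydronaphthalene-1,4-dione
Product: 9 (8aR)-4-[(tert-butyldimethylsilyl)oxy]-3-methoxy-2,5,5,8a-tetramethyl-6-[(triisopropylsilyl)oxy]-5,8-dihydronaphthalen-1(8aH)-one
Conditions: t-BuMe2SiOTf, Et3N, CH2Cl2, 0 °C to rt
Reagents that add atoms: tert-butyldimethylsilyl triflate, CC(C)(C)[Si](C)(C)OS(=O)(=O)C(F)(F)F
Why: Soft enolisation of the C1 ketone of 8, whose only α-hydrogen is the C8a methine, masks the more electrophilic carbonyl as a silyl dienol ether, leaves the vinylogous-ester carbonyl as the only electrophile and erases the sacrificial C8a stereocenter.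

Step 7
Reactants: 10 (E)-geranylacetone
Product: 11 4-{(2R,3R)-3-[2-((2R)-3,3-dimethyloxiran-2-yl)ethyl]-3-methyloxiran-2-yl}butan-2-one
Conditions: D-fructose-derived Shi ketone (0.3 equiv), Oxone (2KHSO5·KHSO4·K2SO4), K2CO3, Bu4NHSO4, Na2B4O7 buffer, MeCN–CH2(OMe)2–H2O, 0 °C
Reagents that add atoms: potassium peroxymonosulfate, [K+].[O-]S(=O)(=O)OO
Why: Shi asymmetric epoxidation: the chiral dioxirane should epoxidise both electron-rich trisubstituted alkenes through the spiro transition state, giving the R configuration at each epoxide CH carbon (reagent control), which is the source of C9a and C5a of the target.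

Step 8
Reactants: 11 4-{(2R,3R)-3-[2-((2R)-3,3-dimethyloxiran-2-yl)ethyl]-3-methyloxiran-2-yl}butan-2-one; 12 (benzyloxy)acetaldehyde
Product: 14 1-(benzyloxy)-6-{(2R,3R)-3-[2-((2R)-3,3-dimethyloxiran-2-yl)ethyl]-3-methyloxiran-2-yl}-2-hydroxyhexan-4-one (both C2 epimers), via lithium enolate 13 (not isolated)
Conditions: LiN(i-Pr)2, THF, −78 °C; then 12, −78 °C; H2O quench
Reagents that add atoms: none
Why: Kinetic deprotonation of the methyl ketone at the methyl group and directed aldol addition to the aldehyde form the carbon chain; the new carbinol center is formed unselectively and is removed in step 9.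

Step 9
Reactants: 14 1-(benzyloxy)-6-{(2R,3R)-3-[2-((2R)-3,3-dimethyloxiran-2-yl)ethyl]-3-methyloxiran-2-yl}-2-hydroxyhexan-4-one
Product: 16 (E)-1-(benzyloxy)-6-{(2R,3R)-3-[2-((2R)-3,3-dimethyloxiran-2-yl)ethyl]-3-methyloxiran-2-yl}hex-2-en-4-one, via mesylate 15 (not isolated)
Conditions: MsCl, Et3N (excess), CH2Cl2, 0 °C to rt
Reagents that add atoms: none
Why: Mesylation of the β-hydroxy ketone and E1cB elimination should give the (E)-enone, the thermodynamically preferred geometry.

Step 10
Reactants: 16 (E)-1-(benzyloxy)-6-{(2R,3R)-3-[2-((2R)-3,3-dimethyloxiran-2-yl)ethyl]-3-methyloxiran-2-yl}hex-2-en-4-one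
Product: 17 {[(3Z)-1-(benzyloxy)-6-{(2R,3R)-3-[2-((2R)-3,3-dimethyloxiran-2-yl)ethyl]-3-methyloxiran-2-yl}hex-3-en-4-yl]oxy}triethylsilane
Conditions: Et3SiH, RhCl(PPh3)3 (2 mol %), THF, 50 °C
Reagents that add atoms: triethylsilane, CC[SiH](CC)CC
Why: Rhodium-catalysed 1,4-hydrosilylation of an enone with a monohydrosilane places the enol silane double bond regiospecifically toward the benzyloxyethyl arm, which base-mediated enolisation of the saturated ketone could not do.

Step 11
Reactants: 17 {[(3Z)-1-(benzyloxy)-6-{(2R,3R)-3-[2-((2R)-3,3-dimethyloxiran-2-yl)ethyl]-3-methyloxiran-2-yl}hex-3-en-4-yl]oxy}triethylsilane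
Product: 19 (3R,5aR,6R,9aR)-6-[2-(benzyloxy)ethyl]-3-hydroxy-2,2,5a-trimethyloctahydro-1-benzoxepin-7(2H)-one, via triethylsilyl ether 18 (not isolated)
Conditions: Et3SiOTf (0.3 equiv), 2,6-di-tert-butyl-4-methylpyridine, CH2Cl2, −78 °C; then 1 M HCl, THF, rt
Reagents that add atoms: none
Why: In this silyl-triflate-promoted tandem oxa-/carbacyclisation of a diepoxy enol silane, the activated terminal epoxide is opened at its tertiary carbon by the oxygen of the internal epoxide (oxepane) and the resulting epoxonium ion is opened with inversion at its tertiary carbon by the enol silane carbon (cyclohexanone), so the trans ring fusion and the C5a/C9a configurations derive from the (R,R)-epoxide, while C6, α to the ketone, equilibrates to the equatorial side chain in the acidic work-up.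

Step 12
Reactants: 19 (3R,5aR,6R,9aR)-6-[2-(benzyloxy)ethyl]-3-hydroxy-2,2,5a-trimethyloctahydro-1-benzoxepin-7(2H)-one
Product: 20 (3R,5aR,6S,9aR)-6-[2-(benzyloxy)ethyl]-2,2,5a-trimethyl-7-methylideneoctahydro-1-benzoxepin-3-ol
Conditions: Ph3PCH3Br, KOt-Bu (excess), THF, 0 °C to reflux
Reagents that add atoms: methyltriphenylphosphonium bromide, C[P+](c1ccccc1)(c1ccccc1)c1ccccc1.[Br-]
Why: Wittig methylenation of the α-monosubstituted cyclohexanone with excess ylide tolerates the free hydroxyl as its alkoxide, and any epimerisation at C6 under the basic conditions returns to the favoured equatorial side chain before olefination.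

Step 13
Reactants: 20 (3R,5aR,6S,9aR)-6-[2-(benzyloxy)ethyl]-2,2,5a-trimethyl-7-methylideneoctahydro-1-benzoxepin-3-ol
Product: 22 (3R,5aR,6S,7S,9aR)-6-(2-hydroxyethyl)-2,2,5a,7-tetramethyloctahydro-1-benzoxepin-3-ol, via benzyl ether 21 (not isolated)
Conditions: H2 (1 atm), PtO2, EtOAc, rt; then Pd(OH)2 on carbon, EtOH, H2
Reagents that add atoms: none
Why: Heterogeneous hydrogenation should deliver hydrogen to the exocyclic alkene from the face opposite the axial C5a methyl group (1,3-diaxial shielding, as in the hydrogenation of labdane 8(17)-enes), which sets C7 with its methyl cis to the angular methyl, and hydrogenolysis then frees the primary alcohol.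

Step 14
Reactants: 22 (3R,5aR,6S,7S,9aR)-6-(2-hydroxyethyl)-2,2,5a,7-tetramethyloctahydro-1-benzoxepin-3-ol
Product: 23 (3R,5aR,6S,7S,9aR)-6-(2-iodoethyl)-2,2,5a,7-tetramethyloctahydro-1-benzoxepin-3-ol
Conditions: I2, PPh3, imidazole, CH2Cl2, 0 °C
Reagents that add atoms: iodine, II
Why: Appel-type iodination should be selective for the primary hydroxyl over the secondary hydroxyl, which is hindered by the adjacent gem-dimethyl carbon.

Step 15
Reactants: 23 (3R,5aR,6S,7S,9aR)-6-(2-iodoethyl)-2,2,5a,7-tetramethyloctahydro-1-benzoxepin-3-ol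
Product: 24 (5aR,6S,7S,9aR)-6-(2-iodoethyl)-2,2,5a,7-tetramethyloctahydro-1-benzoxepin-3(2H)-one
Conditions: Dess–Martin periodinane, CH2Cl2, 0 °C to rt
Reagents that add atoms: none
Why: Dess–Martin oxidation of the secondary alcohol gives the oxepanone without touching the primary iodide, and no stereocenter is α to the new ketone.

Step 16
Reactants: 24 (5aR,6S,7S,9aR)-6-(2-iodoethyl)-2,2,5a,7-tetramethyloctahydro-1-benzoxepin-3(2H)-one
Product: 25 tert-butyl{[(5aR,6S,7S,9aR)-6-(2-iodoethyl)-2,2,5a,7-tetramethyl-2,5,5a,6,7,8,9,9a-octahydro-1-benzoxepin-3-yl]oxy}dimethylsilane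
Conditions: t-BuMe2SiOTf, Et3N, CH2Cl2, −78 to 0 °C
Reagents that add atoms: tert-butyldimethylsilyl triflate, CC(C)(C)[Si](C)(C)OS(=O)(=O)C(F)(F)F
Why: Soft enolisation can only occur toward the single α-CH2 group (the other α-carbon is quaternary), so the ketone is masked regiospecifically as a silyl enol ether that tolerates the organolithium chemistry of step 17.

Step 17
Reactants: 25 tert-butyl{[(5aR,6S,7S,9aR)-6-(2-iodoethyl)-2,2,5a,7-tetramethyl-2,5,5a,6,7,8,9,9a-octahydro-1-benzoxepin-3-yl]oxy}dimethylsilane; 9 (8aR)-4-[(tert-butyldimethylsilyl)oxy]-3-methoxy-2,5,5,8a-tetramethyl-6-[(triisopropylsilyl)oxy]-5,8-dihydronaphthalen-1(8aH)-one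
Product: 28 (4aS)-1-hydroxy-3,4a,8,8-tetramethyl-4-{2-[(5aR,6S,7S,9aR)-2,2,5a,7-tetramethyl-3-oxooctahydro-1-benzoxepin-6-yl]ethyl}-4a,5,6,8-tetrahydronaphthalene-2,7-dione (CNP0302807.1), via alkyllithium 26 (not isolated), via lithium alkoxide 27 (not isolated)
Conditions: t-BuLi (2.1 equiv), Et2O–pentane, −78 °C; then 9, THF, −78 to 0 °C; then 48% aq. HF, MeCN, 0 °C to rt
Reagents that add atoms: water, O
Why: Iodine–lithium exchange gives the primary alkyllithium, which adds 1,2 to the only carbonyl of 9 (Stork–Danheiser alkylation of a vinylogous ester that has no enolisable hydrogen), and aqueous HF then ionises the tertiary allylic alcohol, hydrolyses the methyl enol ether with 1,3-carbonyl transposition and cleaves all three silyl enol ethers, the liberated 1,2-dione enolising toward C8a to the diosphenol, so that the carbinol center formed on addition is destroyed and no existing stereocenter is at risk.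

**Compound list**

1 | 2,6-dimethyl-1,4-benzoquinone | CC1=CC(=O)C=C(C)C1=O | starting material
2 | 2,3-dibromo-2,6-dimethylcyclohex-5-ene-1,4-dione (racemic, not isolated) | CC1=CC(=O)C(Br)C(C)(Br)C1=O | intermediate
3 | 3-bromo-2,6-dimethyl-1,4-benzoquinone | CC1=CC(=O)C(Br)=C(C)C1=O | intermediate
4 | 2-methoxy-3,5-dimethyl-1,4-benzoquinone | COC1=C(C)C(=O)C(C)=CC1=O | intermediate
5 | 4-methylpent-1-en-3-ol (racemic) | C=CC(O)C(C)C | starting material
6 | 4-methylpent-1-en-3-one | C=CC(=O)C(C)C | intermediate
7 | 4-methyl-3-[(triisopropylsilyl)oxy]penta-1,3-diene | C=CC(O[Si](C(C)C)(C(C)C)C(C)C)=C(C)C | intermediate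
8 | (4aR,8aS)-2-methoxy-3,4a,8,8-tetramethyl-7-[(triisopropylsilyl)oxy]-4a,5,8,8a-tetrahydronaphthalene-1,4-dione | COC1=C(C)C(=O)[C@]2(C)CC=C(O[Si](C(C)C)(C(C)C)C(C)C)C(C)(C)[C@@H]2C1=O | intermediate
9 | (8aR)-4-[(tert-butyldimethylsilyl)oxy]-3-methoxy-2,5,5,8a-tetramethyl-6-[(triisopropylsilyl)oxy]-5,8-dihydronaphthalen-1(8aH)-one | COC1=C(C)C(=O)[C@]2(C)CC=C(O[Si](C(C)C)(C(C)C)C(C)C)C(C)(C)C2=C1O[Si](C)(C)C(C)(C)C | intermediate
10 | (E)-geranylacetone, (5E)-6,10-dimethylundeca-5,9-dien-2-one | CC(=O)CC/C=C(\C)CCC=C(C)C | starting material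
11 | 4-{(2R,3R)-3-[2-((2R)-3,3-dimethyloxiran-2-yl)ethyl]-3-methyloxiran-2-yl}butan-2-one | CC(=O)CC[C@H]1O[C@]1(C)CC[C@H]1OC1(C)C | intermediate
12 | (benzyloxy)acetaldehyde | O=CCOCc1ccccc1 | starting material
13 | kinetic (terminal) lithium enolate of 11 (not isolated) | [Li]OC(=C)CC[C@H]1O[C@]1(C)CC[C@H]1OC1(C)C | intermediate
14 | 1-(benzyloxy)-6-{(2R,3R)-3-[2-((2R)-3,3-dimethyloxiran-2-yl)ethyl]-3-methyloxiran-2-yl}-2-hydroxyhexan-4-one (both C2 epimers) | O=C(CC(O)COCc1ccccc1)CC[C@H]1O[C@]1(C)CC[C@H]1OC1(C)C | intermediate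
15 | methanesulfonate of 14 (not isolated) | O=C(CC(OS(C)(=O)=O)COCc1ccccc1)CC[C@H]1O[C@]1(C)CC[C@H]1OC1(C)C | intermediate
16 | (E)-1-(benzyloxy)-6-{(2R,3R)-3-[2-((2R)-3,3-dimethyloxiran-2-yl)ethyl]-3-methyloxiran-2-yl}hex-2-en-4-one | O=C(/C=C/COCc1ccccc1)CC[C@H]1O[C@]1(C)CC[C@H]1OC1(C)C | intermediate
17 | {[(3Z)-1-(benzyloxy)-6-{(2R,3R)-3-[2-((2R)-3,3-dimethyloxiran-2-yl)ethyl]-3-methyloxiran-2-yl}hex-3-en-4-yl]oxy}triethylsilane | CC[Si](CC)(CC)O/C(=C\CCOCc1ccccc1)CC[C@H]1O[C@]1(C)CC[C@H]1OC1(C)C | intermediate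
18 | (3R,5aR,6R,9aR)-6-[2-(benzyloxy)ethyl]-2,2,5a-trimethyl-3-[(triethylsilyl)oxy]octahydro-1-benzoxepin-7(2H)-one (not isolated) | c1ccccc1COCC[C@H]2C(=O)CC[C@H]3OC(C)(C)[C@H](O[Si](CC)(CC)CC)CC[C@@]32C | intermediate
19 | (3R,5aR,6R,9aR)-6-[2-(benzyloxy)ethyl]-3-hydroxy-2,2,5a-trimethyloctahydro-1-benzoxepin-7(2H)-one | c1ccccc1COCC[C@H]2C(=O)CC[C@H]3OC(C)(C)[C@H](O)CC[C@@]32C | intermediate
20 | (3R,5aR,6S,9aR)-6-[2-(benzyloxy)ethyl]-2,2,5a-trimethyl-7-methylideneoctahydro-1-benzoxepin-3-ol | c1ccccc1COCC[C@H]2C(=C)CC[C@H]3OC(C)(C)[C@H](O)CC[C@@]32C | intermediate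
21 | (3R,5aR,6S,7S,9aR)-6-[2-(benzyloxy)ethyl]-2,2,5a,7-tetramethyloctahydro-1-benzoxepin-3-ol (not isolated) | c1ccccc1COCC[C@H]2[C@@H](C)CC[C@H]3OC(C)(C)[C@H](O)CC[C@@]32C | intermediate
22 | (3R,5aR,6S,7S,9aR)-6-(2-hydroxyethyl)-2,2,5a,7-tetramethyloctahydro-1-benzoxepin-3-ol | OCC[C@H]2[C@@H](C)CC[C@H]3OC(C)(C)[C@H](O)CC[C@@]32C | intermediate
23 | (3R,5aR,6S,7S,9aR)-6-(2-iodoethyl)-2,2,5a,7-tetramethyloctahydro-1-benzoxepin-3-ol | ICC[C@H]2[C@@H](C)CC[C@H]3OC(C)(C)[C@H](O)CC[C@@]32C | intermediate
24 | (5aR,6S,7S,9aR)-6-(2-iodoethyl)-2,2,5a,7-tetramethyloctahydro-1-benzoxepin-3(2H)-one | ICC[C@H]2[C@@H](C)CC[C@H]3OC(C)(C)C(=O)CC[C@@]32C | intermediate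
25 | tert-butyl{[(5aR,6S,7S,9aR)-6-(2-iodoethyl)-2,2,5a,7-tetramethyl-2,5,5a,6,7,8,9,9a-octahydro-1-benzoxepin-3-yl]oxy}dimethylsilane | ICC[C@H]2[C@@H](C)CC[C@H]3OC(C)(C)C(O[Si](C)(C)C(C)(C)C)=CC[C@@]32C | intermediate
26 | primary alkyllithium from 25 (not isolated) | [Li]CC[C@H]2[C@@H](C)CC[C@H]3OC(C)(C)C(O[Si](C)(C)C(C)(C)C)=CC[C@@]32C | intermediate
27 | lithium alkoxide from 1,2-addition of 26 to the C1 carbonyl of 9 (both C1 epimers, not isolated) | COC1=C(C)C(O[Li])(CC[C@H]3[C@@H](C)CC[C@H]4OC(C)(C)C(O[Si](C)(C)C(C)(C)C)=CC[C@@]43C)[C@]2(C)CC=C(O[Si](C(C)C)(C(C)C)C(C)C)C(C)(C)C2=C1O[Si](C)(C)C(C)(C)C | intermediate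
28 | (4aS)-1-hydroxy-3,4a,8,8-tetramethyl-4-{2-[(5aR,6S,7S,9aR)-2,2,5a,7-tetramethyl-3-oxooctahydro-1-benzoxepin-6-yl]ethyl}-4a,5,6,8-tetrahydronaphthalene-2,7-dione | CC1=C(CC[C@H]2[C@@H](C)CC[C@H]3OC(C)(C)C(=O)CC[C@@]32C)[C@]2(C)CCC(=O)C(C)(C)C2=C(O)C1=O | target

**Summary**

Total step count: 17. Longest linear sequence: 11 steps (10 to 28, steps 7 to 17); the left half needs steps 1, 2, 5 and 6, and the diene needs steps 3 and 4.

Steps most likely to fail:

1. Step 5 (the step that goes beyond precedent). What may go wrong is poor facial discrimination by the chiral acid, reversal of regiochemistry if the acid binds the C1 carbonyl, or protodesilylation of the diene before it reacts. Fallback: starting from 4 and 7, the cycloaddition is run with an achiral Lewis acid of the kind known to bind the vinylogous-ester carbonyl of methoxyquinones and to drive hindered silyloxydienes (BF3·OEt2, or AlBr3/AlMe3, CH2Cl2, −78 °C). This gives the cis adduct as the racemate, that is 8 together with the (4aS,8aR)-enantiomer of 8 F1. The enantiomers are then separated by preparative chromatography on a chiral stationary phase, and the route is rejoined at 8.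

2. Step 17. What may go wrong is silyl transfer from the oxepanone enol ether to the organolithium during the exchange, or incomplete unveiling of that enol ether, so that the right half arrives damaged at the union. Fallback: starting from 23 and 9, the hydroxyl of 23 is deprotonated with MeLi and the iodide is exchanged with t-BuLi to give the O,C-dilithio species F4. Addition to 9 gives the dilithium alkoxide adduct F5, and aqueous HF in MeCN then gives the 3-hydroxy analogue of the target F6. The secondary alcohol is oxidised last with buffered Dess–Martin periodinane (the diosphenol hydroxyl is an enol, not a carbinol), and the route is rejoined at 28.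

3. Step 13. What may go wrong is insufficient facial selectivity in the hydrogenation, or migration of the exocyclic double bond into the ring before reduction, which would scramble C7 and C6. Fallback: starting from 20, hydroboration with the bulky 9-borabicyclo[3.3.1]nonane followed by NaOH/H2O2 should add from the face opposite the axial angular methyl group without alkene migration and give the 7-hydroxymethyl diol F2. Selective tosylation of the primary hydroxyl (TsCl, pyridine) gives the primary tosylate F3, and reduction with LiEt3BH gives 21, where the route is rejoined before the hydrogenolysis to 22.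

Further compounds

F1 | step 5 | (4aS,8aR)-2-methoxy-3,4a,8,8-tetramethyl-7-[(triisopropylsilyl)oxy]-4a,5,8,8a-tetrahydronaphthalene-1,4-dione (enantiomer of 8) | COC1=C(C)C(=O)[C@@]2(C)CC=C(O[Si](C(C)C)(C(C)C)C(C)C)C(C)(C)[C@H]2C1=O
F2 | step 13 | (3R,5aR,6S,7S,9aR)-6-[2-(benzyloxy)ethyl]-7-(hydroxymethyl)-2,2,5a-trimethyloctahydro-1-benzoxepin-3-ol | c1ccccc1COCC[C@H]2[C@@H](CO)CC[C@H]3OC(C)(C)[C@H](O)CC[C@@]32C
F3 | step 13 | primary 4-methylbenzenesulfonate of F2 | c1ccccc1COCC[C@H]2[C@@H](COS(=O)(=O)c4ccc(C)cc4)CC[C@H]3OC(C)(C)[C@H](O)CC[C@@]32C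
F4 | step 17 | O,C-dilithio species from 23 | [Li]CC[C@H]2[C@@H](C)CC[C@H]3OC(C)(C)[C@H](O[Li])CC[C@@]32C
F5 | step 17 | dilithium alkoxide adduct of F4 and 9 | COC1=C(C)C(O[Li])(CC[C@H]3[C@@H](C)CC[C@H]4OC(C)(C)[C@H](O[Li])CC[C@@]43C)[C@]2(C)CC=C(O[Si](C(C)C)(C(C)C)C(C)C)C(C)(C)C2=C1O[Si](C)(C)C(C)(C)C
F6 | step 17 | (4aS)-1-hydroxy-4-{2-[(3R,5aR,6S,7S,9aR)-3-hydroxy-2,2,5a,7-tetramethyloctahydro-1-benzoxepin-6-yl]ethyl}-3,4a,8,8-tetramethyl-4a,5,6,8-tetrahydronaphthalene-2,7-dione | CC1=C(CC[C@H]2[C@@H](C)CC[C@H]3OC(C)(C)[C@H](O)CC[C@@]32C)[C@]2(C)CCC(=O)C(C)(C)C2=C(O)C1=O
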